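The route rests on cutting the bond between the carbinol carbon and its guaiacyl ring. In the oxolane ring (O-1, C-2 to C-5, numbered as oxolan-3-ol) the C-3 hydroxyl and the C-5 side chain are cis, so the carbinol carbon can be held as a lactone carbonyl bridging O-3 and C-5 in a strained 2,5-dioxabicyclo[2.2.1]heptan-3-one. An aryllithium opens this temporary ring: one operation forms the aryl–carbon bond, releases the strain, frees the C-3 hydroxyl and gives an aryl ketone whose α-carbon, a bridgehead until then, has kept its cis configuration. Chelation-controlled reduction sets the carbinol centre. Both aryl groups come from one bromide, the bicycle from (S)-5-(hydroxymethyl)butenolide.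

Key step: step 5

Remark on the chemistry: bicyclic lactone 10 is assumed to survive aqueous work-up and rapid chromatography, as its N-acyl 5-aza analogues do; otherwise it is carried crude into step 5.

Step 1
Reactants: 1 (5S)-5-(hydroxymethyl)furan-2(5H)-one
Product: 2 (5S)-5-{[(tert-butyldimethylsilyl)oxy]methyl}furan-2(5H)-one
Conditions: TBSCl, imidazole, DMF, 0 °C → rt
Reagents that add atoms: tert-butyldimethylsilyl chloride CC(C)(C)[Si](C)(C)Cl
Why: Imidazole-promoted silyl ether formation masks the primary hydroxyl as an ether that survives the organocopper step and is a poor leaving group for elimination from the butenolide; no stereocentre is touched.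

Step 2
Reactants: 2 (5S)-5-{[(tert-butyldimethylsilyl)oxy]methyl}furan-2(5H)-one; 3 1-(benzyloxy)-4-bromo-2-methoxybenzene
Product: 6 (4R,5S)-4-[4-(benzyloxy)-3-methoxyphenyl]-5-{[(tert-butyldimethylsilyl)oxy]methyl}oxolan-2-one, via arylmagnesium bromide 4 (not isolated), via silyl ketene acetal 5 (not isolated)
Conditions: 3, Mg, THF, rt; then CuBr·SMe2 (20 mol %), Me3SiCl, 2, THF, −78 °C; aq. NH4Cl
Reagents that add atoms: none
Why: Copper-catalysed conjugate addition of an aryl Grignard reagent, accelerated by Me3SiCl, should deliver the aryl group to the butenolide face anti to the C-5 silyloxymethyl group, which sets C-4 as R (4,5-trans), and silyl ketene acetal 5 is hydrolysed to the lactone on work-up.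

Step 3
Reactants: 6 (4R,5S)-4-[4-(benzyloxy)-3-methoxyphenyl]-5-{[(tert-butyldimethylsilyl)oxy]methyl}oxolan-2-one
Product: 7 (4R,5S)-4-[4-(benzyloxy)-3-methoxyphenyl]-5-(bromomethyl)oxolan-2-one
Conditions: Ph3PBr2 (preformed, free of Br2), CH2Cl2, 0 °C → rt
Reagents that add atoms: bromotriphenylphosphonium bromide Br[P+](c1ccccc1)(c1ccccc1)c1ccccc1.[Br-]
Why: Direct conversion of a primary silyl ether into the bromide with Ph3PBr2 (silyl transfer to bromide, oxyphosphonium formation and SN2 displacement by bromide, as in the Appel reaction) installs the leaving group without a separate deprotection and touches no stereocentre.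

Step 4
Reactants: 7 (4R,5S)-4-[4-(benzyloxy)-3-methoxyphenyl]-5-(bromomethyl)oxolan-2-one
Product: 10 (1S,4S,7R)-7-[4-(benzyloxy)-3-methoxyphenyl]-2,5-dioxabicyclo[2.2.1]heptan-3-one, via potassium enolate 8 (not isolated), via potassium alkoxide 9 (not isolated)
Conditions: KN(SiMe3)2, THF, −78 °C; 2-(benzenesulfonyl)-3-phenyloxaziridine, −78 °C; then → rt (high dilution)
Reagents that add atoms: 2-(benzenesulfonyl)-3-phenyloxaziridine O=S(=O)(N1OC1c1ccccc1)c1ccccc1
Why: Enolate hydroxylation with an N-sulfonyloxaziridine (Davis oxidation) is followed in the same flask by an intramolecular Williamson etherification: the oxidant should attack the enolate face anti to the neighbouring aryl group, which sets C-3 of the lactone as S with its oxygen cis to the bromomethyl group, and on warming the alkoxide displaces bromide in a 5-exo-tet closure that only this cis epimer can undergo.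

Step 5
Reactants: 10 (1S,4S,7R)-7-[4-(benzyloxy)-3-methoxyphenyl]-2,5-dioxabicyclo[2.2.1]heptan-3-one; 3 1-(benzyloxy)-4-bromo-2-methoxybenzene
Product: 13 [(2S,3R,4S)-3-[4-(benzyloxy)-3-methoxyphenyl]-4-hydroxyoxolan-2-yl][4-(benzyloxy)-3-methoxyphenyl]methanone, via aryllithium 11 (not isolated), via lithium hemiketalate 12 (not isolated)
Conditions: 3, n-BuLi, THF, −78 °C; added slowly (1.05 equiv) to 10, THF, −78 °C; AcOH, −78 °C
Reagents that add atoms: none
Why: The aryllithium adds to the lactone carbonyl of 10, which is activated by the strain of the 2,5-dioxabicyclo[2.2.1]heptan-3-one, from the face of the O–CH2 bridge (the other face is covered by the 7-aryl group) to give lithium hemiketalate 12; on protonation this collapses by acyl–oxygen cleavage, releasing the strain and unveiling the ketone and the ring hydroxyl of 13. The closest known reaction type is the addition of aryllithium reagents to lactones to give lactols or hydroxy ketones, as used for C-aryl glycosides. No ring is closed; the lactone ring is opened and the oxolane remains. No new stereocentre survives (the hemiketal carbon is transient), and the three ring stereocentres are untouched because only the acyl C–O bond breaks. The step needs mono-addition and no epimerization next to the carbonyl: the hemiketalate masks the ketone until the acidic quench, the strained lactone should outcompete any ketone set free early, and the α-carbon is a bridgehead that cannot enolize in 10.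

Step 6
Reactants: 13 [(2S,3R,4S)-3-[4-(benzyloxy)-3-methoxyphenyl]-4-hydroxyoxolan-2-yl][4-(benzyloxy)-3-methoxyphenyl]methanone
Product: 14 (3S,4R,5S)-4-[4-(benzyloxy)-3-methoxyphenyl]-5-[(R)-[4-(benzyloxy)-3-methoxyphenyl](hydroxy)methyl]oxolan-3-ol
Conditions: Zn(BH4)2, Et2O–CH2Cl2, −40 → 0 °C; aq. NH4Cl
Reagents that add atoms: none
Why: Chelation-controlled reduction of an α-alkoxy ketone (Cram chelate model): zinc bridges the carbonyl oxygen and the ring oxygen, and hydride is delivered to the face opposite the aryl-bearing ring carbon, which should give the anti (erythro) alcohol, that is the R carbinol.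

Step 7
Reactants: 14 (3S,4R,5S)-4-[4-(benzyloxy)-3-methoxyphenyl]-5-[(R)-[4-(benzyloxy)-3-methoxyphenyl](hydroxy)methyl]oxolan-3-ol
Product: 15 (3S,4R,5S)-5-[(R)-hydroxy(4-hydroxy-3-methoxyphenyl)methyl]-4-(4-hydroxy-3-methoxyphenyl)oxolan-3-ol
Conditions: H2 (1 atm), Pd/C, EtOAc, rt
Reagents that add atoms: none
Why: Catalytic hydrogenolysis of the two benzyl aryl ethers, which should be cleaved faster than the benzylic carbinol C–O bond under neutral conditions, unveils both phenols without touching a stereocentre.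

Compound list
1 | (5S)-5-(hydroxymethyl)furan-2(5H)-one | O=C1C=C[C@@H](CO)O1 | starting material
2 | (5S)-5-{[(tert-butyldimethylsilyl)oxy]methyl}furan-2(5H)-one | O=C1C=C[C@@H](CO[Si](C)(C)C(C)(C)C)O1 | intermediate
3 | 1-(benzyloxy)-4-bromo-2-methoxybenzene | COc1cc(Br)ccc1OCc1ccccc1 | starting material
4 | [4-(benzyloxy)-3-methoxyphenyl]magnesium bromide (not isolated) | COc1cc([Mg]Br)ccc1OCc1ccccc1 | intermediate
5 | tert-butyl{[(2S,3R)-3-[4-(benzyloxy)-3-methoxyphenyl]-5-[(trimethylsilyl)oxy]-2,3-dihydrofuran-2-yl]methoxy}dimethylsilane, the silyl ketene acetal (not isolated) | C[Si](C)(C)OC1=C[C@H](c2ccc(OCc3ccccc3)c(OC)c2)[C@@H](CO[Si](C)(C)C(C)(C)C)O1 | intermediate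
6 | (4R,5S)-4-[4-(benzyloxy)-3-methoxyphenyl]-5-{[(tert-butyldimethylsilyl)oxy]methyl}oxolan-2-one | COc1cc([C@H]2CC(=O)O[C@@H]2CO[Si](C)(C)C(C)(C)C)ccc1OCc1ccccc1 | intermediate
7 | (4R,5S)-4-[4-(benzyloxy)-3-methoxyphenyl]-5-(bromomethyl)oxolan-2-one | COc1cc([C@H]2CC(=O)O[C@@H]2CBr)ccc1OCc1ccccc1 | intermediate
8 | potassium (2S,3R)-3-[4-(benzyloxy)-3-methoxyphenyl]-2-(bromomethyl)-2,3-dihydrofuran-5-olate, the enolate of 7 (not isolated) | [K+].[O-]C1=C[C@H](c2ccc(OCc3ccccc3)c(OC)c2)[C@@H](CBr)O1 | intermediate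
9 | potassium (3S,4S,5S)-4-[4-(benzyloxy)-3-methoxyphenyl]-5-(bromomethyl)-2-oxooxolan-3-olate (not isolated) | COc1cc([C@H]2[C@H]([O-])C(=O)O[C@@H]2CBr)ccc1OCc1ccccc1.[K+] | intermediate
10 | (1S,4S,7R)-7-[4-(benzyloxy)-3-methoxyphenyl]-2,5-dioxabicyclo[2.2.1]heptan-3-one | COc1cc([C@H]2[C@@H](C3=O)OC[C@H]2O3)ccc1OCc1ccccc1 | intermediate
11 | [4-(benzyloxy)-3-methoxyphenyl]lithium (not isolated) | COc1cc([Li])ccc1OCc1ccccc1 | intermediate
12 | lithium (1S,4S,7R)-3,7-bis[4-(benzyloxy)-3-methoxyphenyl]-2,5-dioxabicyclo[2.2.1]heptan-3-olate, configuration at the hemiketal carbon C-3 left open (not isolated) | COc1cc([C@H]2[C@@H](C3([O-])c4ccc(OCc5ccccc5)c(OC)c4)OC[C@H]2O3)ccc1OCc1ccccc1.[Li+] | intermediate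
13 | [(2S,3R,4S)-3-[4-(benzyloxy)-3-methoxyphenyl]-4-hydroxyoxolan-2-yl][4-(benzyloxy)-3-methoxyphenyl]methanone | COc1cc([C@H]2[C@@H](C(=O)c3ccc(OCc4ccccc4)c(OC)c3)OC[C@H]2O)ccc1OCc1ccccc1 | intermediate
14 | (3S,4R,5S)-4-[4-(benzyloxy)-3-methoxyphenyl]-5-[(R)-[4-(benzyloxy)-3-methoxyphenyl](hydroxy)methyl]oxolan-3-ol | COc1cc([C@H]2[C@@H]([C@H](O)c3ccc(OCc4ccccc4)c(OC)c3)OC[C@H]2O)ccc1OCc1ccccc1 | intermediate
15 | (3S,4R,5S)-5-[(R)-hydroxy(4-hydroxy-3-methoxyphenyl)methyl]-4-(4-hydroxy-3-methoxyphenyl)oxolan-3-ol | COc1cc([C@H]2[C@@H]([C@H](O)c3ccc(O)c(OC)c3)OC[C@H]2O)ccc1O | target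

Total step count: 7. Longest linear sequence: 7 steps (1 → 15); bromide 3 enters twice, in steps 2 and 5.

Steps most likely to fail

Step 4. Ring closure of the alkoxide to the strained bicycle may be slower than intermolecular acyl transfer between lactone molecules, and the facial selectivity of the oxidation may be incomplete. The fallback sets out from 7 and comes back at 13. The hydroxylation is quenched with AcOH at −78 °C and the hydroxy bromide (3S,4S,5S)-4-[4-(benzyloxy)-3-methoxyphenyl]-5-(bromomethyl)-3-hydroxyoxolan-2-one F1 is isolated. K2CO3 in MeOH at 0 °C should open the lactone to methyl (2S,3S,4S)-3-[4-(benzyloxy)-3-methoxyphenyl]-5-bromo-2,4-dihydroxypentanoate F2, which is not isolated. Its C-2 hydroxyl closes the unstrained oxolane onto C-5 with loss of bromide (5-exo-tet) to give methyl (2S,3R,4S)-3-[4-(benzyloxy)-3-methoxyphenyl]-4-hydroxyoxolane-2-carboxylate F3. MeNHOMe·HCl and i-PrMgCl in THF at −20 °C convert the ester into the Weinreb amide (2S,3R,4S)-3-[4-(benzyloxy)-3-methoxyphenyl]-4-hydroxy-N-methoxy-N-methyloxolane-2-carboxamide F4. Aryllithium 11 (2.2 equiv, THF, −78 °C) then gives ketone 13 through the stable chelated adduct.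

Step 5. Double addition may occur if the hemiketalate collapses before the quench, and the centre next to the carbonyl may epimerize once the ketone is unmasked. The fallback sets out from 10 and comes back at 13. i-Bu2AlH in CH2Cl2 at −78 °C reduces the lactone to the hydroxy aldehyde (2S,3R,4S)-3-[4-(benzyloxy)-3-methoxyphenyl]-4-hydroxyoxolane-2-carbaldehyde F5, handled as its mixture with the bicyclic lactol. Grignard reagent 4 (3 equiv, THF, −78 → 0 °C) adds once, over-addition being impossible at this oxidation level, to give (3S,4R,5S)-4-[4-(benzyloxy)-3-methoxyphenyl]-5-{[4-(benzyloxy)-3-methoxyphenyl](hydroxy)methyl}oxolan-3-ol as both carbinol epimers F6. MnO2 in CH2Cl2 should oxidize only the benzylic alcohol and give 13, after which step 6 sets the carbinol centre as planned.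

Step 7. Over-reduction may occur: once the para-phenol is free, the benzylic carbinol C–O bond may be hydrogenolysed. The fallback sets out from 13 and comes back at 15. The benzyl ethers are removed at the ketone stage (H2, Pd/C, EtOAc), where no benzylic alcohol is present, to give [(2S,3R,4S)-4-hydroxy-3-(4-hydroxy-3-methoxyphenyl)oxolan-2-yl](4-hydroxy-3-methoxyphenyl)methanone F7. Chelation-controlled reduction with excess Zn(BH4)2 in Et2O–THF then gives 15 directly.

Further compounds
F1 | step 4 | (3S,4S,5S)-4-[4-(benzyloxy)-3-methoxyphenyl]-5-(bromomethyl)-3-hydroxyoxolan-2-one | COc1cc([C@H]2[C@H](O)C(=O)O[C@@H]2CBr)ccc1OCc1ccccc1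
F2 | step 4 | methyl (2S,3S,4S)-3-[4-(benzyloxy)-3-methoxyphenyl]-5-bromo-2,4-dihydroxypentanoate (not isolated) | COc1cc([C@H]([C@H](O)CBr)[C@H](O)C(=O)OC)ccc1OCc1ccccc1
F3 | step 4 | methyl (2S,3R,4S)-3-[4-(benzyloxy)-3-methoxyphenyl]-4-hydroxyoxolane-2-carboxylate | COc1cc([C@H]2[C@@H](C(=O)OC)OC[C@H]2O)ccc1OCc1ccccc1
F4 | step 4 | (2S,3R,4S)-3-[4-(benzyloxy)-3-methoxyphenyl]-4-hydroxy-N-methoxy-N-methyloxolane-2-carboxamide | COc1cc([C@H]2[C@@H](C(=O)N(C)OC)OC[C@H]2O)ccc1OCc1ccccc1
F5 | step 5 | (2S,3R,4S)-3-[4-(benzyloxy)-3-methoxyphenyl]-4-hydroxyoxolane-2-carbaldehyde | COc1cc([C@H]2[C@@H](C=O)OC[C@H]2O)ccc1OCc1ccccc1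
F6 | step 5 | (3S,4R,5S)-4-[4-(benzyloxy)-3-methoxyphenyl]-5-{[4-(benzyloxy)-3-methoxyphenyl](hydroxy)methyl}oxolan-3-ol as both carbinol epimers | COc1cc([C@H]2[C@@H](C(O)c3ccc(OCc4ccccc4)c(OC)c3)OC[C@H]2O)ccc1OCc1ccccc1
F7 | step 7 | [(2S,3R,4S)-4-hydroxy-3-(4-hydroxy-3-methoxyphenyl)oxolan-2-yl](4-hydroxy-3-methoxyphenyl)methanone | COc1cc([C@H]2[C@@H](C(=O)c3ccc(O)c(OC)c3)OC[C@H]2O)ccc1O
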